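Numbering used throughout: the chain of the target is numbered from the ester carbonyl (C1) to the brominated carbon (C20); the ring oxygen joins C5 and C8.

## The problem

The target is a C20 methyl ester with one ring, a 2,5-disubstituted oxolane (O, C5, C6, C7, C8). The butanoate arm C1–C4 sits on C5, and C8 carries a twelve-carbon arm with a conjugated (E)-enyne (C9≡C10–C11=C12) and a terminal (Z)-bromoalkene (C19=C20). The two stereocentres, C5 (R) and C8 (S), are trans across the ring oxygen and are separated by two bare methylenes. Neither has a neighbouring substituent that could relay its configuration, so each must be set by a reagent or through the ring-forming event. C8 is both propargylic and α to oxygen, so its C–H and C–O bonds are at risk from strong base and from acid once the alkyne is in place. The enyne and the bromoalkene exclude hydrogenation, dissolving metals and radical reductions after the tail is attached, so ring saturation and all redox work on the ester arm must come first and the tail last. The feature that opens the key step is that C6 and C7 are unsubstituted and C5 carries a four-carbon arm. C5 and C6 together with C4, C3 and C2 can therefore be folded into a cyclopent-2-enyl ring on oxygen whose alkene (C6=C2) is exchanged by metathesis for C6=C7, a vinyl group on C8 supplying C7 and C1 arriving as the capping methylene.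

## Retrosynthesis

**C10–C11.** The first cut is the sp–sp2 bond between the alkyne and the (E)-alkene, dividing 27 into the terminal alkyne 21 and the bromo-iodo diene 26. Cutting C8–C9 instead would set C8 late by addition to an oxocarbenium ion with uncertain trans selectivity, and making the bromoalkene after the coupling would put a geometry-defining olefination at the very end. The cut removes every sensitive group of the tail from the ring chemistry. The forward coupling must insert into the C–I bond of 26 and leave its C–Br bond alone.

**The tail.** Diene 26 is traced to the bromoenyne 24 (C11–I bond, anti-Markovnikov syn addition across the terminal alkyne), 24 to non-8-ynal 23 (C19=C20 by a Z-selective one-carbon olefination) and 23 to commercial non-8-yn-1-ol 22. Making the bromoalkene first keeps the light-sensitive iodoalkene out of the basic olefination. The forward sequence needs Z control in the olefination and a hydrometalation that distinguishes a terminal alkyne from a disubstituted bromoalkene.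

**Adjustments on the ring core.** No skeletal bond is cut between 21 and the dihydrofuran 14. Compound 21 comes from the silylalkyne 20 by desilylation, 20 from acid 19 by O-methylation, 19 from alcohol 17 by oxidation of C1, 17 from the dihydrofuranyl alcohol 16 by saturation of C6=C7, and 16 from 14 by anti-Markovnikov hydration of C1=C2. The order is fixed by reactivity: the terminal alkene must be hydroborated before the ring alkene is reduced, because a metal-free hydrogen transfer would take the terminal alkene first. The silyl cap stays on until the alkyne is needed, since it shields the triple bond through hydroboration, reduction and oxidation.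

**Key disconnection, C6=C7.** The ring alkene of 14 is opened in the retrosynthetic sense and C6 is reconnected to C2, giving the cyclopent-2-enyl ether 13. Against a ring closure that forms a C–O bond and creates a stereocentre, this cut creates none: both carbinol carbons are already fixed in the ether. Against plain diene metathesis of an acyclic ether, the carbocycle supplies C2–C4 at the correct length with no separate chain synthesis. Ether 13 is made of two small allylic units, a large simplification. The forward reaction needs only chemoselectivity for the intramolecular exchange.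

**O–C8.** Ether 13 is cut at the bond between oxygen and C8, giving (1R)-cyclopent-2-en-1-ol 10 (used as its copper alkoxide 12) and the linear carbonate 6. Cutting O–C5 instead would mean substitution at a cyclopentenyl carbon through a symmetrical allyl intermediate, which erases the configuration unless a second chiral catalyst intervenes. On the C8 side, a branched-selective allylic substitution turns an achiral linear carbonate into the stereocentre, so no labile secondary propargylic electrophile has to be made. The forward step must deliver the branched regioisomer, set C8 under ligand control regardless of the alkoxide, and leave the C–O bond of 10 intact.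

**The two small fragments.** Carbonate 6 comes from allylic alcohol 5, 5 from enynoate 4 by ester reduction, and 4 from aldehyde 2 and phosphonate 1 by forming the future C7=C8 alkene with E geometry. Alcohol 10 comes from the bromo alcohol 8 by removal of bromine, and 8 from commercial enone 7 by enantioselective carbonyl reduction. The bromine is a temporary control element that enlarges the steric difference between the two arms of the ketone.

## Roads not taken

**Alternative 1:** The cut is the ring O–C5 bond, made by contracting a pyranose. Nitrous acid would diazotise the amine on sugar carbon 2 of D-glucosamine A1, the ring oxygen would displace dinitrogen with inversion, and the pyranose would contract to 2,5-anhydro-D-mannose A2.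

- Merits: A1 is a cheap chiral-pool material, and A2 is reached from A1 in one step with both ring stereocentres and their trans relationship in place, with no asymmetric catalyst and no doubt about configuration. In this respect the road from A1 is better than the chosen plan.
- Weak points: A2 has hydroxyl groups on the carbons that become C6 and C7, which the target lacks, so two deoxygenations are needed. The two ends of A2 must be told apart. The α-alkoxy aldehyde of A2, which epimerises easily, must become the alkyne by one-carbon homologation. The hydroxymethyl end must be extended by three carbons to the ester arm. Several protecting-group operations follow, and the longest line from A1 would run well beyond a dozen steps.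
- Comparison: the chosen plan must prove two catalytic asymmetric steps, which the road through A1 and A2 avoids. Against that it carries no surplus oxygen, uses a single protecting group (the silyl cap on the alkyne) and brings every ring carbon in at the right oxidation level.

**Alternative 2:** The cuts are O–C5 and C4–C3. Co(modp)2, a divalent cobalt bis(β-diketonate), under O2 would cyclise (3S)-1-(triisopropylsilyl)hept-6-en-1-yn-3-ol A3 in the 5-exo mode with 2,5-trans preference. The C4 radical would add to methyl acrylate A4 and a hydrogen-atom donor would finish the chain, giving the oxolane ester A5, which is compound 20 of the chosen route.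

- Merits: A3 is one or two steps from simple materials, so A5 would be reached in about three steps against eleven steps in all (nine in the longest line) for 20 here. Only C8 has to be set in advance in A3; C5 follows by substrate control. On step economy this road is clearly ahead.
- Weak points: the trans preference depends on the C8 substituent of A3 taking a pseudo-equatorial place in the cyclisation. A slim alkynyl group is the least convincing substituent for that, so the trans/cis ratio of A5 is uncertain. The C4 radical must add to A4 faster than it is reduced to the methyl-substituted oxolane or trapped by oxygen, which calls for excess A4 and invites telomers.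
- Comparison: the chosen plan is longer. It offers in return two stereocentres under separate reagent control, a ring closure with no stereochemical question, and no three-component radical competition. If A3 cyclised with high trans selectivity, alternative 2 would be the more economical route to A5.

**Alternative 3:** The cut is O–C8. CuOTf (monovalent copper) with a chiral pybox ligand and iPr2NEt would convert both C8 epimers of methyl (5R)-8-(acetyloxy)-5-hydroxydec-9-ynoate A6 into one copper allenylidene. The C5 hydroxyl would then attack C8 to close the oxolane as methyl 4-[(2R,5S)-5-ethynyloxolan-2-yl]butanoate A7, which is compound 21 of the chosen route.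

- Merits: C8 of A6 need not be set beforehand, the terminal alkyne of A7 is formed directly, and there is no ring alkene to saturate and no silyl group to remove. A7 is one coupling from the target. On these counts this road is as good as or better than the chosen one.
- Weak points: A6 is a 5-hydroxy ester whose nucleophilic hydroxyl cannot be protected, so δ-lactonisation under the amine base competes with etherification. The ligand must cooperate with, or override, the existing C5 centre of A6 across a flexible tether. Capture of copper allenylidenes by an aliphatic hydroxyl within the molecule is much less established than capture by nitrogen or phenol nucleophiles.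
- Comparison: the chosen plan brings in the ester only after the ring exists, so it has no lactone channel of the kind open to A6. Both stereocentres are fixed before ring formation by separate, well-understood catalysts, at the price of more steps than the road to A7.

Key step: step 7

Assumption: the (Sa,S,S) phosphoramidite L, (11bS)-N,N-bis[(1S)-1-phenylethyl]dinaphtho[2,1-d:1′,2′-f][1,3,2]dioxaphosphepin-4-amine, is taken to direct the alkoxide to the face that gives (S) at C8, by analogy with aryl- and alkenyl-substituted allyl carbonates; if the first run shows the opposite sense, the mirror-image ligand is used and nothing else changes.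

## Route

Step 1
Reactants: 1 triethyl phosphonoacetate; 2 3-(triisopropylsilyl)prop-2-ynal
Product: 4 ethyl (2E)-5-(triisopropylsilyl)pent-2-en-4-ynoate, via sodiated phosphonoacetate 3 (not isolated)
Conditions: NaH, THF, 0 °C; then 2, −78 → 0 °C
Reagents that add atoms: none
Why: Horner–Wadsworth–Emmons olefination: the stabilised phosphonate carbanion adds reversibly to the aldehyde and the anti adduct eliminates fastest, so the (E)-enoate should dominate; the bulky silyl cap keeps the ynal from conjugate addition.

Step 2
Reactants: 4 ethyl (2E)-5-(triisopropylsilyl)pent-2-en-4-ynoate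
Product: 5 (2E)-5-(triisopropylsilyl)pent-2-en-4-yn-1-ol
Conditions: iBu2AlH (2.2 equiv), CH2Cl2, −78 °C; aq. potassium sodium tartrate
Reagents that add atoms: none
Why: Hydride reduction of an α,β-unsaturated ester to the allylic alcohol, 1,2-selective with iBu2AlH at low temperature; the silylalkyne is not hydroaluminated at −78 °C.

Step 3
Reactants: 5 (2E)-5-(triisopropylsilyl)pent-2-en-4-yn-1-ol
Product: 6 tert-butyl (2E)-5-(triisopropylsilyl)pent-2-en-4-yn-1-yl carbonate
Conditions: Boc2O, Bu4NHSO4 (cat.), aq. NaOH, CH2Cl2, 0 °C → rt
Reagents that add atoms: di-tert-butyl dicarbonate, CC(C)(C)OC(=O)OC(=O)OC(C)(C)C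
Why: Phase-transfer O-acylation to the mixed carbonate; the tert-butyl carbonate is chosen because the tert-butoxide it releases in step 6 is too hindered to compete with the copper alkoxide.

Step 4
Reactants: 7 2-bromocyclopent-2-en-1-one
Product: 8 (1R)-2-bromocyclopent-2-en-1-ol
Conditions: (S)-1-methyl-3,3-diphenyltetrahydro-1H,3H-pyrrolo[1,2-c][1,3,2]oxazaborole (10 mol%), BH3·SMe2, THF, −20 °C; MeOH
Reagents that add atoms: none
Why: Corey–Bakshi–Shibata reduction: the ketone binds the catalyst boron with the α-bromoalkenyl arm as the large group and borane held on nitrogen delivers hydride to one carbonyl face, which for the (S)-catalyst should give the (1R) alcohol; the bromine only enlarges the size difference between the two arms, which is too small in cyclopent-2-enone itself.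

Step 5
Reactants: 8 (1R)-2-bromocyclopent-2-en-1-ol
Product: 10 (1R)-cyclopent-2-en-1-ol, via dilithiated cyclopentenolate 9 (not isolated)
Conditions: tBuLi (3.1 equiv), Et2O, −78 °C; then MeOH, −78 °C → rt; careful distillation
Reagents that add atoms: none
Why: Bromine–lithium exchange followed by protonation: the first equivalent of tBuLi forms the alkoxide, the second exchanges the alkenyl bromide and the third destroys tert-butyl bromide; C1 is not touched, so the configuration is kept, and the by-products are gases or salts, which suits a volatile product.

Step 6
Reactants: 10 (1R)-cyclopent-2-en-1-ol; 6 tert-butyl (2E)-5-(triisopropylsilyl)pent-2-en-4-yn-1-yl carbonate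
Product: 13 triisopropyl{(3S)-3-[(1R)-cyclopent-2-en-1-yloxy]pent-4-en-1-yn-1-yl}silane, via lithium cyclopentenolate 11 (not isolated), via copper cyclopentenolate 12 (not isolated)
Conditions: 10 (1.5 equiv), nBuLi, THF, 0 °C; CuI, rt; then 6, [Ir(cod)Cl]2 (2 mol%), (Sa,S,S)-L (4 mol%, activated with nPrNH2), THF, rt
Reagents that add atoms: none
Why: Iridium-catalysed branched-selective allylic etherification: the cyclometalated iridium phosphoramidite ionises the linear carbonate to an alkynyl-substituted allyl complex and the monovalent copper alkoxide attacks the substituted terminus anti to the metal, the ligand deciding the face so that C8 should form as (S) largely independent of the alkoxide; the C–O bond of 10 is not broken, so (1R) is carried into the ether.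

Step 7
Reactants: 13 triisopropyl{(3S)-3-[(1R)-cyclopent-2-en-1-yloxy]pent-4-en-1-yn-1-yl}silane
Product: 14 (2R,5S)-2-(but-3-en-1-yl)-5-[(triisopropylsilyl)ethynyl]-2,5-dihydrofuran
Conditions: second-generation Grubbs catalyst (5 mol%), ethylene (1 atm), CH2Cl2 (0.01 M), 25–40 °C
Reagents that add atoms: ethylene, C=C
Why: Ring-rearrangement metathesis: a ruthenium alkylidene formed at the terminal vinyl group (C7) adds across the cyclopentene alkene (C6=C2) by [2+2] cycloaddition, cycloreversion forms C6=C7 and moves the carbene to C2, and ethylene caps it as the C2=C1 vinyl group while returning the methylidene; entry by methylidene opening of the cyclopentene followed by ring closure leads to the same product. The closest known reaction type is the ring-rearrangement metathesis of cyclopent-2-enyl allyl ethers and N-allyl cyclopentenyl amines to 2,5-dihydrofurans and 2,5-dihydropyrroles under ethylene. The dihydrofuran is closed by five-membered ring-closing metathesis, the only new ring bond being C6=C7, and the carbocycle opens in the same catalytic turn. No stereocentre is created: the C5–O and C8–O bonds and both carbinol C–H bonds are untouched, so the (1R,3S) ether should give the (2R,5S) trans ring. The selectivity needed is chemoselectivity for the intramolecular exchange over oligomerisation and cross-metathesis, which high dilution and ethylene (it cleaves dimers and speeds carbene turnover) are meant to secure. The product side should be favoured because its ring alkene is flanked by two substituted allylic carbons and re-enters the cycle only slowly. The alkyne should not interfere, since the triisopropylsilyl group blocks enyne metathesis and the 1,4-enyne spacing allows no ring closure onto it.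

Step 8
Reactants: 14 (2R,5S)-2-(but-3-en-1-yl)-5-[(triisopropylsilyl)ethynyl]-2,5-dihydrofuran
Product: 16 4-[(2R,5S)-5-[(triisopropylsilyl)ethynyl]-2,5-dihydrofuran-2-yl]butan-1-ol, via alkylborane 15 (not isolated)
Conditions: 9-BBN (1.15 equiv), THF, 0 °C → rt; then NaBO3·4H2O, H2O, rt
Reagents that add atoms: sodium perborate, [Na+].[Na+].O[B-]1(O)OO[B-](O)(O)OO1
Why: Anti-Markovnikov hydroboration–oxidation: 9-BBN adds to a monosubstituted terminal alkene far faster than to a cis-disubstituted ring alkene and leaves the hindered silylalkyne alone; perborate oxidises the C–B bond under near-neutral conditions that should not isomerise the dihydrofuran.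

Step 9
Reactants: 16 4-[(2R,5S)-5-[(triisopropylsilyl)ethynyl]-2,5-dihydrofuran-2-yl]butan-1-ol
Product: 17 4-[(2R,5S)-5-[(triisopropylsilyl)ethynyl]oxolan-2-yl]butan-1-ol
Conditions: TsNHNH2 (excess, in portions), NaOAc, DME/H2O, 85 °C
Reagents that add atoms: none
Why: Diimide reduction: concerted syn transfer of two hydrogens to the unhindered cis ring alkene; the alkyne, shielded by three isopropyl groups and the branched C8, should react much more slowly, and with no metal present the allylic and propargylic C–O bonds are not hydrogenolysed.

Step 10
Reactants: 17 4-[(2R,5S)-5-[(triisopropylsilyl)ethynyl]oxolan-2-yl]butan-1-ol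
Product: 19 4-[(2R,5S)-5-[(triisopropylsilyl)ethynyl]oxolan-2-yl]butanoic acid, via oxolanylbutanal 18 (not isolated)
Conditions: TEMPO (0.2 equiv), PhI(OAc)2 (2.2 equiv), MeCN/H2O (1:1), rt
Reagents that add atoms: water, O
Why: Oxoammonium-mediated oxidation of a primary alcohol to the aldehyde, hydration and a second oxidation to the acid; the conditions are metal-free and near neutral, so the ether C–H bonds and the silylalkyne are left alone.

Step 11
Reactants: 19 4-[(2R,5S)-5-[(triisopropylsilyl)ethynyl]oxolan-2-yl]butanoic acid
Product: 20 methyl 4-[(2R,5S)-5-[(triisopropylsilyl)ethynyl]oxolan-2-yl]butanoate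
Conditions: MeI, K2CO3, DMF, rt
Reagents that add atoms: iodomethane, CI
Why: SN2 O-alkylation of the carboxylate; the base is too weak to disturb C8.

Step 12
Reactants: 20 methyl 4-[(2R,5S)-5-[(triisopropylsilyl)ethynyl]oxolan-2-yl]butanoate
Product: 21 methyl 4-[(2R,5S)-5-ethynyloxolan-2-yl]butanoate
Conditions: Bu4NF (1.1 equiv), THF, 0 °C → rt
Reagents that add atoms: none
Why: Fluoride-induced protodesilylation of the alkynylsilane; a short reaction with a slight excess of fluoride should spare the methyl ester and the C8 stereocentre.

Step 13
Reactants: 22 non-8-yn-1-ol
Product: 23 non-8-ynal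
Conditions: TEMPO (0.1 equiv), PhI(OAc)2 (1.1 equiv), CH2Cl2, rt
Reagents that add atoms: none
Why: Oxoammonium-mediated alcohol oxidation, which stops at the aldehyde in the absence of water and does not touch the terminal alkyne.

Step 14
Reactants: 23 non-8-ynal
Product: 24 (1Z)-1-bromodec-1-en-9-yne
Conditions: [Ph3PCH2Br]Br, KOtBu, THF, −78 °C; then 23, −78 °C → rt
Reagents that add atoms: (bromomethyl)triphenylphosphonium bromide, BrC[P+](c1ccccc1)(c1ccccc1)c1ccccc1.[Br-]
Why: Wittig olefination with a non-stabilised α-bromo ylide under kinetic control, which passes through the cis oxaphosphetane and should give the (Z)-bromoalkene; the low temperature and the absence of excess base guard against dehydrobromination.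

Step 15
Reactants: 24 (1Z)-1-bromodec-1-en-9-yne
Product: 26 (1Z,9E)-1-bromo-10-iododeca-1,9-diene, via alkenylzirconocene chloride 25 (not isolated)
Conditions: Cp2Zr(H)Cl (1.15 equiv), THF, rt, dark; then I2, 0 °C
Reagents that add atoms: iodine, II
Why: Hydrozirconation–iodination: syn addition of Zr–H to the terminal alkyne places zirconium on the terminal carbon and iodinolysis with retention gives the (E)-iodoalkene; the terminal alkyne reacts within minutes, whereas the disubstituted bromoalkene should be inert to a slight excess of reagent.

Step 16
Reactants: 21 methyl 4-[(2R,5S)-5-ethynyloxolan-2-yl]butanoate; 26 (1Z,9E)-1-bromo-10-iododeca-1,9-diene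
Product: 27 methyl 4-[(2R,5S)-5-[(3E,11Z)-12-bromododeca-3,11-dien-1-yn-1-yl]oxolan-2-yl]butanoate
Conditions: Pd(PPh3)4 (5 mol%), CuI (10 mol%), iPr2NH, THF, degassed, 0 °C → rt
Reagents that add atoms: none
Why: Sonogashira coupling: zerovalent palladium inserts into the alkenyl C–I bond much faster than into the C–Br bond at or below room temperature, both alkene geometries are retained, and the amine base is too weak to affect C8 or the ester.

## Compound list

1 | triethyl phosphonoacetate | CCOC(=O)CP(=O)(OCC)OCC | starting material
2 | 3-(triisopropylsilyl)prop-2-ynal | O=CC#C[Si](C(C)C)(C(C)C)C(C)C | starting material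
3 | sodium salt of the triethyl phosphonoacetate carbanion (formed in the flask) | [Na+].CCOC(=O)[CH-]P(=O)(OCC)OCC | intermediate
4 | ethyl (2E)-5-(triisopropylsilyl)pent-2-en-4-ynoate | CCOC(=O)/C=C/C#C[Si](C(C)C)(C(C)C)C(C)C | intermediate
5 | (2E)-5-(triisopropylsilyl)pent-2-en-4-yn-1-ol | OC/C=C/C#C[Si](C(C)C)(C(C)C)C(C)C | intermediate
6 | tert-butyl (2E)-5-(triisopropylsilyl)pent-2-en-4-yn-1-yl carbonate | CC(C)(C)OC(=O)OC/C=C/C#C[Si](C(C)C)(C(C)C)C(C)C | intermediate
7 | 2-bromocyclopent-2-en-1-one | O=C1CCC=C1Br | starting material
8 | (1R)-2-bromocyclopent-2-en-1-ol | O[C@H]1C(Br)=CCC1 | intermediate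
9 | lithium (1R)-2-lithiocyclopent-2-en-1-olate (formed in the flask) | [Li]O[C@H]1C([Li])=CCC1 | intermediate
10 | (1R)-cyclopent-2-en-1-ol | O[C@H]1C=CCC1 | intermediate
11 | lithium (1R)-cyclopent-2-en-1-olate (formed in the flask) | [Li]O[C@H]1C=CCC1 | intermediate
12 | copper (1R)-cyclopent-2-en-1-olate, monovalent copper (formed in the flask) | [Cu]O[C@H]1C=CCC1 | intermediate
13 | triisopropyl{(3S)-3-[(1R)-cyclopent-2-en-1-yloxy]pent-4-en-1-yn-1-yl}silane | C=C[C@@H](C#C[Si](C(C)C)(C(C)C)C(C)C)O[C@H]1C=CCC1 | intermediate
14 | (2R,5S)-2-(but-3-en-1-yl)-5-[(triisopropylsilyl)ethynyl]-2,5-dihydrofuran | C=CCC[C@@H]1C=C[C@@H](C#C[Si](C(C)C)(C(C)C)C(C)C)O1 | intermediate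
15 | 9-{4-[(2R,5S)-5-[(triisopropylsilyl)ethynyl]-2,5-dihydrofuran-2-yl]butyl}-9-borabicyclo[3.3.1]nonane (formed in the flask) | C1CCC2CCCC1B2CCCC[C@@H]1C=C[C@@H](C#C[Si](C(C)C)(C(C)C)C(C)C)O1 | intermediate
16 | 4-[(2R,5S)-5-[(triisopropylsilyl)ethynyl]-2,5-dihydrofuran-2-yl]butan-1-ol | OCCCC[C@@H]1C=C[C@@H](C#C[Si](C(C)C)(C(C)C)C(C)C)O1 | intermediate
17 | 4-[(2R,5S)-5-[(triisopropylsilyl)ethynyl]oxolan-2-yl]butan-1-ol | OCCCC[C@@H]1CC[C@@H](C#C[Si](C(C)C)(C(C)C)C(C)C)O1 | intermediate
18 | 4-[(2R,5S)-5-[(triisopropylsilyl)ethynyl]oxolan-2-yl]butanal (formed in the flask) | O=CCCC[C@@H]1CC[C@@H](C#C[Si](C(C)C)(C(C)C)C(C)C)O1 | intermediate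
19 | 4-[(2R,5S)-5-[(triisopropylsilyl)ethynyl]oxolan-2-yl]butanoic acid | OC(=O)CCC[C@@H]1CC[C@@H](C#C[Si](C(C)C)(C(C)C)C(C)C)O1 | intermediate
20 | methyl 4-[(2R,5S)-5-[(triisopropylsilyl)ethynyl]oxolan-2-yl]butanoate | COC(=O)CCC[C@@H]1CC[C@@H](C#C[Si](C(C)C)(C(C)C)C(C)C)O1 | intermediate
21 | methyl 4-[(2R,5S)-5-ethynyloxolan-2-yl]butanoate | COC(=O)CCC[C@@H]1CC[C@@H](C#C)O1 | intermediate
22 | non-8-yn-1-ol | OCCCCCCCC#C | starting material
23 | non-8-ynal | O=CCCCCCCC#C | intermediate
24 | (1Z)-1-bromodec-1-en-9-yne | Br/C=C\CCCCCCC#C | intermediate
25 | [(1E,9Z)-10-bromodeca-1,9-dien-1-yl]chlorobis(cyclopentadienyl)zirconium (formed in the flask) | Br/C=C\CCCCCC/C=C/[Zr](Cl)(C1C=CC=C1)C1C=CC=C1 | intermediate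
26 | (1Z,9E)-1-bromo-10-iododeca-1,9-diene | Br/C=C\CCCCCC/C=C/I | intermediate
27 | methyl 4-[(2R,5S)-5-[(3E,11Z)-12-bromododeca-3,11-dien-1-yn-1-yl]oxolan-2-yl]butanoate | COC(=O)CCC[C@@H]1CC[C@@H](C#C/C=C/CCCCCC/C=C\Br)O1 | target

## Step count and risk

Total: 16 steps. Longest linear sequence: 11 steps (steps 1, 2, 3, 6, 7, 8, 9, 10, 11, 12, 16). The cyclopentenol branch (steps 4, 5) and the tail branch (steps 13–15) are shorter.

**Step 7 (key step).** The vinyl group sits on a carbon that also carries the alkynyl group and the ether oxygen, so loading of the catalyst there may be slow. Opening of the cyclopentene by the methylidene and cross-metathesis between molecules could then outrun ring closure, or the carbene could be held unproductively by the ether oxygen, so that turnover stalls short of completion. The fallback avoids opening a carbocycle; it sets out from carbonate 6 and comes back to the route at alcohol 16. Commercial 5-[(tert-butyldimethylsilyl)oxy]pentanal and CH2=CHMgBr would give the racemic alcohol 7-[(tert-butyldimethylsilyl)oxy]hept-1-en-3-ol F1. Sharpless kinetic resolution (Ti(OiPr)4, L-(+)-diisopropyl tartrate, tBuOOH) would leave (3R)-7-[(tert-butyldimethylsilyl)oxy]hept-1-en-3-ol F2, the (3S) antipode being removed by epoxidation. The copper alkoxide of F2 would be coupled with 6 under the conditions of step 6 to give the acyclic diene ether F3, in which both carbinol carbons already have the required configuration. Plain ring-closing metathesis of F3 with second-generation Grubbs catalyst would join the two vinyl groups that flank the ether oxygen and give the silyl-protected dihydrofuran F4, with the oxygenated arm already in place. Pyridinium p-toluenesulfonate in methanol would then remove the tert-butyldimethylsilyl group of F4 and give 16.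

**Step 6.** The electrophile is an enynyl carbonate and the nucleophile a hindered secondary allylic alkoxide. Attack at the unsubstituted allyl terminus (linear ether), slow ionisation, or eroded face selectivity in a mismatched pairing could lower regio- or diastereoselectivity. The fallback sets C8 before the ether is made and forms the cyclopentenyl C–O bond by palladium catalysis; it sets out from aldehyde 2 and comes back at ether 13. CH2=CHMgBr would add to 2 to give racemic 1-(triisopropylsilyl)pent-4-en-1-yn-3-ol F5. Sharpless kinetic resolution with L-(+)-diisopropyl tartrate should, by the usual mnemonic, leave (3S)-1-(triisopropylsilyl)pent-4-en-1-yn-3-ol F6. Racemic cyclopent-2-en-1-yl methyl carbonate F7 would be made from commercial racemic cyclopent-2-en-1-ol and methyl chloroformate. The zinc alkoxide of F6 (Et2Zn) would be allylated with F7 under Pd2(dba)3 and the C2-symmetric N,N′-(trans-cyclohexane-1,2-diyl)bis[2-(diphenylphosphanyl)benzamide] ligand. The symmetrical cyclopentenyl complex of palladium makes both enantiomers of F7 converge, and the ligand enantiomer is chosen by the established mnemonic to give the (1R) ether 13.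

**Step 9.** Diimide disproportionates, so conversion may stall, and pushing the reaction with more reagent could begin to reduce the silylalkyne to the alkenylsilane. The fallback masks the alkyne; it sets out from 16 and comes back at 17. Co2(CO)8 in CH2Cl2 would convert 16 into its hexacarbonyldicobalt alkyne complex F8. Diimide, generated at room temperature from dipotassium azodicarboxylate and acetic acid and used in large excess, would then reduce only the ring alkene and give the saturated complex F9. Oxidative decomplexation of F9 with Fe(NO3)3·9H2O in ethanol would release 17.

**Step 16.** Coupling could also begin at the (Z)-bromoalkene once the iodide is consumed, and oxidative homocoupling of alkyne 21 could compete, both at the cost of the most advanced material. The fallback attaches a tail with a single halide and builds the bromoalkene last; it sets out from 21 and 22 and comes back at 27. Alcohol 22 would be hydrozirconated with Cp2Zr(H)Cl (2.2 equiv) and iodinated to give (8E)-9-iodonon-8-en-1-ol F10. Sonogashira coupling of F10 with 21 would give the enynol F11, and Dess–Martin oxidation of F11 would give the aldehyde F12. Wittig olefination of F12 with the ylide from [Ph3PCH2Br]Br and KOtBu at −78 °C would give 27, so that the Z selectivity then has to be achieved on the full molecule.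

## Further compounds

F1 | step 7 | rac-7-[(tert-butyldimethylsilyl)oxy]hept-1-en-3-ol | CC(C)(C)[Si](C)(C)OCCCCC(O)C=C
F2 | step 7 | (3R)-7-[(tert-butyldimethylsilyl)oxy]hept-1-en-3-ol | CC(C)(C)[Si](C)(C)OCCCC[C@@H](O)C=C
F3 | step 7 | tert-butyldimethyl{[(5R)-5-{[(3S)-1-(triisopropylsilyl)pent-4-en-1-yn-3-yl]oxy}hept-6-en-1-yl]oxy}silane | C=C[C@@H](C#C[Si](C(C)C)(C(C)C)C(C)C)O[C@H](CCCCO[Si](C)(C)C(C)(C)C)C=C
F4 | step 7 | tert-butyldimethyl{4-[(2R,5S)-5-[(triisopropylsilyl)ethynyl]-2,5-dihydrofuran-2-yl]butoxy}silane | CC(C)(C)[Si](C)(C)OCCCC[C@@H]1C=C[C@@H](C#C[Si](C(C)C)(C(C)C)C(C)C)O1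
F5 | step 6 | rac-1-(triisopropylsilyl)pent-4-en-1-yn-3-ol | C=CC(O)C#C[Si](C(C)C)(C(C)C)C(C)C
F6 | step 6 | (3S)-1-(triisopropylsilyl)pent-4-en-1-yn-3-ol | C=C[C@H](O)C#C[Si](C(C)C)(C(C)C)C(C)C
F7 | step 6 | rac-cyclopent-2-en-1-yl methyl carbonate | COC(=O)OC1C=CCC1
F8 | step 9 | hexacarbonyldicobalt complex of the alkyne of 4-[(2R,5S)-5-[(triisopropylsilyl)ethynyl]-2,5-dihydrofuran-2-yl]butan-1-ol | OCCCC[C@@H]1C=C[C@@H](C23C4([Si](C(C)C)(C(C)C)C(C)C)[Co]2(=C=O)(=C=O)(=C=O)[Co]34(=C=O)(=C=O)=C=O)O1
F9 | step 9 | hexacarbonyldicobalt complex of the alkyne of 4-[(2R,5S)-5-[(triisopropylsilyl)ethynyl]oxolan-2-yl]butan-1-ol | OCCCC[C@@H]1CC[C@@H](C23C4([Si](C(C)C)(C(C)C)C(C)C)[Co]2(=C=O)(=C=O)(=C=O)[Co]34(=C=O)(=C=O)=C=O)O1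
F10 | step 16 | (8E)-9-iodonon-8-en-1-ol | OCCCCCCC/C=C/I
F11 | step 16 | methyl 4-[(2R,5S)-5-[(3E)-11-hydroxyundec-3-en-1-yn-1-yl]oxolan-2-yl]butanoate | COC(=O)CCC[C@@H]1CC[C@@H](C#C/C=C/CCCCCCCO)O1
F12 | step 16 | methyl 4-[(2R,5S)-5-[(3E)-11-oxoundec-3-en-1-yn-1-yl]oxolan-2-yl]butanoate | COC(=O)CCC[C@@H]1CC[C@@H](C#C/C=C/CCCCCCC=O)O1
A1 | alternative 1 | D-glucosamine (2-amino-2-deoxy-D-glucopyranose) | C([C@@H]1[C@H]([C@@H]([C@H](C(O1)O)N)O)O)O
A2 | alternative 1 | 2,5-anhydro-D-mannose | O=C[C@H]1O[C@H](CO)[C@@H](O)[C@@H]1O
A3 | alternative 2 | (3S)-1-(triisopropylsilyl)hept-6-en-1-yn-3-ol | C=CCC[C@H](O)C#C[Si](C(C)C)(C(C)C)C(C)C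
A4 | alternative 2 | methyl acrylate | C=CC(=O)OC
A5 | alternative 2 | methyl 4-[(2R,5S)-5-[(triisopropylsilyl)ethynyl]oxolan-2-yl]butanoate | COC(=O)CCC[C@@H]1CC[C@@H](C#C[Si](C(C)C)(C(C)C)C(C)C)O1
A6 | alternative 3 | methyl (5R)-8-(acetyloxy)-5-hydroxydec-9-ynoate (both C8 epimers) | COC(=O)CCC[C@@H](O)CCC(OC(C)=O)C#C
A7 | alternative 3 | methyl 4-[(2R,5S)-5-ethynyloxolan-2-yl]butanoate | COC(=O)CCC[C@@H]1CC[C@@H](C#C)O1
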